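Numbering: ring A = C1–C6 (C3 hydroxyl, C4=C5), chain C7–C15 then C15'–C7', ring B = C1'–C6' (C3' and C5' hydroxyls). The retrosynthesis first removes the ring A silyl ether, then cuts the C13'–C14' single bond (Stille) into the C22 alkenylstannane 16 and the C18 alkenyl iodide 33.
Feature that allows this: C14' is the CH end of the E C14'=C15' alkene and C13' the methyl-bearing end of the E C12'=C13' alkene. The bond between these two sp2 carbons separates ring A (cyclohexadienylidene unit C4=C5–C6=C7) from ring B (acid-sensitive tertiary allylic C5' alcohol beside C6'=C7'), so a neutral, stereoretentive palladium coupling can complete the eleven-alkene chain last.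
Further cuts, half A: C15–C15' (Stille linchpin), C14=C15 (Takai), C12=C13, C10=C11 and C8=C9 (Wittig), C6=C7 (ethynyl addition to the C6 ketone, Meyer–Schuster). Half B: C10'=C11' (HWE), C3'–O (inversion), C5'–O with C6'=C7' (oxirane opening), C8'=C9' (cross-metathesis), C6'–C7' (Stille on an enol triflate).
Forward: ketoisophorone gives the (S)-phorenol silyl ether 3, which feeds both rings. The ring A chain grows from C6 to C14' (steps 3–10), the ring B chain from C6' to C13' (steps 11–17 and 21, phosphonate 32 from steps 18–20). The halves meet in step 22 and desilylation ends the route.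
Stereochemistry: C3 and C3' come from one Noyori transfer hydrogenation; C3' is later inverted (Mitsunobu) because rings A and B carry this oxygen on opposite faces. C5' comes from a hydroxyl-directed epoxidation. C6'=C7' geometry comes from allylic strain in the oxirane opening, C6=C7 from thermodynamic control, and the chain alkenes from E-selective Wittig, HWE, Takai and metathesis steps and retention in both Stille couplings.

Key step: step 22

Remark: aqueous work-up is assumed after every step that leaves a metal alkoxide or amide, and compounds 1, 4, 7, 9, 13, 15, 19, 22 and 28 are taken as commercial.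

Step 1
Reactants: 1 ketoisophorone (2,6,6-trimethylcyclohex-2-ene-1,4-dione)
Product: 2 (4S)-4-hydroxy-2,6,6-trimethylcyclohex-2-en-1-one ((S)-phorenol)
Conditions: RuCl(p-cymene)[(S,S)-TsDPEN] (0.5 mol%), HCO2H/Et3N (5:2), CH2Cl2, 25 °C
Reagents that add atoms: none
Why: Noyori asymmetric transfer hydrogenation should reduce only the less hindered C4 carbonyl (C1 is flanked by the gem-dimethyl carbon and the methylated alkene carbon) and, with the alkene in the place of the aryl group in the CH/π model, the (S,S)-ligand should give the (S)-carbinol, the future C3 of ring A and C3' of ring B.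

Step 2
Reactants: 2 (S)-phorenol
Product: 3 (4S)-4-(tert-butyldimethylsilyloxy)-2,6,6-trimethylcyclohex-2-en-1-one
Conditions: TBSCl, imidazole, DMF, 25 °C
Reagents that add atoms: tert-butyldimethylsilyl chloride, CC(C)(C)[Si](C)(C)Cl
Why: Imidazole-promoted silyl ether formation on a secondary allylic alcohol; no stereocentre is touched.

Step 3
Reactants: 3 silyl ether of (S)-phorenol; 4 ethynylmagnesium bromide
Product: 5 (4S)-4-(tert-butyldimethylsilyloxy)-1-ethynyl-2,6,6-trimethylcyclohex-2-en-1-ol (both C1 epimers)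
Conditions: THF, 0 to 25 °C; then H2O
Reagents that add atoms: ethynylmagnesium bromide (compound 4), C#C[Mg]Br
Why: 1,2-Addition of an alkynyl Grignard reagent to the enone carbonyl, the small sp nucleophile being able to reach the hindered C1 ketone (the later C6); the new carbinol centre is not controlled because step 4 erases it.

Step 4
Reactants: 5 ethynyl carbinol
Product: 6 (2E)-2-[(4S)-4-(tert-butyldimethylsilyloxy)-2,6,6-trimethylcyclohex-2-en-1-ylidene]acetaldehyde
Conditions: Ph3PAuNTf2 (2 mol%), MeOH (1 equiv), toluene, 25 °C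
Reagents that add atoms: none
Why: Gold-catalysed Meyer–Schuster rearrangement (1,3-hydroxyl shift through the allenol) gives the enal; Rupe dehydration is impossible because neither neighbour of the carbinol carbon bears hydrogen, and the C6=C7 geometry should settle thermodynamically with the formyl carbon cis to the gem-dimethyl carbon C1, away from the in-plane C5 methyl (allylic 1,3-strain).

Step 5
Reactants: 6 ring A dienal; 7 2-(triphenylphosphoranylidene)propanal
Product: 8 (2E,4E)-4-[(4S)-4-(tert-butyldimethylsilyloxy)-2,6,6-trimethylcyclohex-2-en-1-ylidene]-2-methylbut-2-enal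
Conditions: toluene, 90 °C
Reagents that add atoms: 2-(triphenylphosphoranylidene)propanal (compound 7), CC(C=O)=P(c1ccccc1)(c1ccccc1)c1ccccc1
Why: Wittig olefination with a stabilized α-methyl ylide is E-selective and neutral, so the C3 centre, which is vinylogously acidic through the aldehyde, is not endangered.

Step 6
Reactants: 8 ring A trienal; 9 N-methoxy-N-methyl-2-(triphenylphosphoranylidene)acetamide
Product: 10 (2E,4E,6E)-6-[(4S)-4-(tert-butyldimethylsilyloxy)-2,6,6-trimethylcyclohex-2-en-1-ylidene]-N-methoxy-N,4-dimethylhexa-2,4-dienamide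
Conditions: toluene, 90 °C
Reagents that add atoms: N-methoxy-N-methyl-2-(triphenylphosphoranylidene)acetamide (compound 9), CON(C)C(=O)C=P(c1ccccc1)(c1ccccc1)c1ccccc1
Why: Wittig olefination with the stabilized Weinreb-amide ylide should give the (E)-enamide under neutral conditions.

Step 7
Reactants: 10 Weinreb amide
Product: 11 (2E,4E,6E)-6-[(4S)-4-(tert-butyldimethylsilyloxy)-2,6,6-trimethylcyclohex-2-en-1-ylidene]-4-methylhexa-2,4-dienal
Conditions: i-Bu2AlH, THF, −78 °C; then aqueous potassium sodium tartrate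
Reagents that add atoms: none
Why: Reduction of a Weinreb amide by the aluminium hydride stops at the chelated tetrahedral intermediate, which releases the aldehyde only on work-up.

Step 8
Reactants: 11 C12 aldehyde; 7 2-(triphenylphosphoranylidene)propanal
Product: 12 (2E,4E,6E,8E)-8-[(4S)-4-(tert-butyldimethylsilyloxy)-2,6,6-trimethylcyclohex-2-en-1-ylidene]-2,6-dimethylocta-2,4,6-trienal
Conditions: toluene, 80 °C
Reagents that add atoms: 2-(triphenylphosphoranylidene)propanal (compound 7), CC(C=O)=P(c1ccccc1)(c1ccccc1)c1ccccc1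
Why: A second E-selective Wittig olefination with the stabilized α-methyl ylide adds C13, its methyl group and C14.

Step 9
Reactants: 12 C14 aldehyde; 13 iodoform
Product: 14 tert-butyl{[(1S,4E)-4-[(2E,4E,6E,8E)-9-iodo-3,7-dimethylnona-2,4,6,8-tetraen-1-ylidene]-3,5,5-trimethylcyclohex-2-en-1-yl]oxy}dimethylsilane
Conditions: CHI3, CrCl2, THF, 0 °C
Reagents that add atoms: iodoform (compound 13), IC(I)I
Why: Takai olefination: the geminal dichromium species from iodoform and CrCl2 adds to the aldehyde and eliminates to give the (E)-alkenyl iodide.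

Step 10
Reactants: 14 C15 alkenyl iodide; 15 (E)-1,2-bis(tributylstannyl)ethene
Product: 16 tributyl{(1E,3E,5E,7E,9E,11E)-11-[(4S)-4-(tert-butyldimethylsilyloxy)-2,6,6-trimethylcyclohex-2-en-1-ylidene]-5,9-dimethylundeca-1,3,5,7,9-pentaen-1-yl}stannane
Conditions: PdCl2(MeCN)2 (5 mol%), DMF, 25 °C, dark (15 in 3 equiv)
Reagents that add atoms: (E)-1,2-bis(tributylstannyl)ethene (compound 15), CCCC[Sn](CCCC)(CCCC)/C=C/[Sn](CCCC)(CCCC)CCCC
Why: Stille coupling of the alkenyl iodide with one tin terminus of the distannane (in excess to suppress double coupling) proceeds with retention at both alkenes and leaves the second tin at C14' as the handle for the key step.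

Step 11
Reactants: 3 silyl ether of (S)-phorenol
Product: 18 (4R)-4-(tert-butyldimethylsilyloxy)-2,6,6-trimethylcyclohex-1-en-1-yl trifluoromethanesulfonate, via lithium enolate 17 (not isolated)
Conditions: LiBH(s-Bu)3 (L-Selectride), THF, −78 °C; then PhNTf2, −78 to 0 °C
Reagents that add atoms: N-phenylbis(trifluoromethanesulfonimide), O=S(=O)(N(c1ccccc1)S(=O)(=O)C(F)(F)F)C(F)(F)F
Why: Conjugate reduction by the bulky borohydride (hydride to the β-carbon C3 of the enone, the later C4', because the carbonyl is shielded by two fully substituted neighbours) gives the only possible enolate regioisomer, which PhNTf2 sulfonylates on oxygen (reductive enol triflate formation).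

Step 12
Reactants: 18 enol triflate; 19 allyltributylstannane
Product: 20 tert-butyldimethyl{[(1R)-3,5,5-trimethyl-4-(prop-2-en-1-yl)cyclohex-3-en-1-yl]oxy}silane
Conditions: Pd(PPh3)4 (5 mol%), LiCl, THF, 65 °C
Reagents that add atoms: allyltributylstannane (compound 19), C=CC[Sn](CCCC)(CCCC)CCCC
Why: Stille coupling of an enol triflate with an allylstannane (chloride promotes the transmetalation) attaches C7' and C8' plus a terminal carbon that metathesis later exchanges.

Step 13
Reactants: 20 allyl silyl ether
Product: 21 (1R)-3,5,5-trimethyl-4-(prop-2-en-1-yl)cyclohex-3-en-1-ol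
Conditions: Bu4NF, THF, 25 °C
Reagents that add atoms: none
Why: Fluoride cleaves the Si–O bond to free the C3' hydroxyl that must direct the epoxidation; no base-sensitive group is present at this stage.

Step 14
Reactants: 21 homoallylic alcohol; 22 methacrolein
Product: 23 (2E)-4-[(4R)-4-hydroxy-2,6,6-trimethylcyclohex-1-en-1-yl]-2-methylbut-2-enal
Conditions: second-generation Hoveyda–Grubbs catalyst (5 mol%), CH2Cl2, 40 °C (22 in 5 equiv)
Reagents that add atoms: methacrolein (compound 22), CC(=C)C=O
Why: Olefin cross-metathesis of the terminal alkene with methacrolein; the tetrasubstituted ring alkene cannot enter the catalytic cycle and the trisubstituted enal should form as the E isomer.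

Step 15
Reactants: 23 skipped dienal
Product: 24 (2E)-4-[(1R,4S,6S)-4-hydroxy-2,2,6-trimethyl-7-oxabicyclo[4.1.0]heptan-1-yl]-2-methylbut-2-enal (oxirane syn to the hydroxyl)
Conditions: VO(acac)2 (5 mol%), t-BuOOH, CH2Cl2, 0 °C
Reagents that add atoms: tert-butyl hydroperoxide, CC(C)(C)OO
Why: Hydroxyl-directed epoxidation: the vanadate ester of the homoallylic C3' hydroxyl delivers the peroxide oxygen to the electron-rich ring alkene on its own face, which is also the face away from the pseudoaxial C1' methyl, so the C5'–C6' oxirane should form syn to the hydroxyl while the electron-poor enal alkene stays untouched.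

Step 16
Reactants: 24 epoxy enal
Product: 25 (2E,4E)-4-[(2S,4S)-2,4-dihydroxy-2,6,6-trimethylcyclohexylidene]-2-methylbut-2-enal (cis-diol; chain cis to the gem-dimethyl carbon)
Conditions: DBU, CH2Cl2, 0 to 25 °C
Reagents that add atoms: none
Why: Vinylogous E1cB opening of the oxirane: DBU removes a C7' hydrogen (γ to the aldehyde), the dienolate expels the C6'–O bond to give the tertiary C5' alcohol with its configuration intact and the C6'=C7' alkene, and C8' should turn away from the oxirane methyl that is cis to C7' (allylic 1,3-strain in the planar dienolate), which places the chain cis to C1' as required; the syn C3' oxygen cannot reach the back side of the oxirane.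

Step 17
Reactants: 25 cis-diol dienal
Product: 27 (2E,4E)-4-[(2S,4R)-2,4-dihydroxy-2,6,6-trimethylcyclohexylidene]-2-methylbut-2-enal (trans-diol), via 4-nitrobenzoate ester 26 (not isolated)
Conditions: PPh3, DIAD, 4-nitrobenzoic acid, THF, 0 to 25 °C; then K2CO3 (cat.), MeOH, 25 °C
Reagents that add atoms: 4-nitrobenzoic acid, OC(=O)c1ccc(cc1)[N+](=O)[O-]
Why: Mitsunobu reaction: the secondary C3' oxyphosphonium ion (the tertiary C5' hydroxyl is not activated) is displaced by 4-nitrobenzoate in an SN2 step with inversion, and methanolysis of the ester frees the (3'R) alcohol, now trans to the C5' hydroxyl.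

Step 18
Reactants: 28 but-2-yn-1-ol
Product: 30 (2E)-3-iodobut-2-en-1-ol, via alkenylzirconocene 29 (not isolated)
Conditions: Cp2Zr(H)Cl (2.2 equiv), THF, 25 to 40 °C; then I2, 0 °C; aqueous work-up
Reagents that add atoms: iodine, [I][I]
Why: Syn hydrozirconation of the internal alkyne by the Schwartz reagent (the first equivalent is consumed as zirconium alkoxide) should place zirconium on C3, the alkyne carbon with the smaller methyl substituent, and iodinolysis with retention gives the (E)-alkenyl iodide.

Step 19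
Reactants: 30 (2E)-3-iodobut-2-en-1-ol
Product: 31 (2E)-1-bromo-3-iodobut-2-ene
Conditions: CBr4, PPh3, CH2Cl2, 0 °C
Reagents that add atoms: carbon tetrabromide, BrC(Br)(Br)Br
Why: Appel reaction: bromide displaces the primary allylic oxyphosphonium ion without touching the alkenyl iodide.

Step 20
Reactants: 31 (2E)-1-bromo-3-iodobut-2-ene
Product: 32 diethyl [(2E)-3-iodobut-2-en-1-yl]phosphonate
Conditions: P(OEt)3, 90 °C
Reagents that add atoms: triethyl phosphite, CCOP(OCC)OCC
Why: Michaelis–Arbuzov reaction: SN2 attack of the phosphite on the primary allylic bromide followed by dealkylation gives the phosphonate.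

Step 21
Reactants: 27 trans-diol dienal; 32 iodo phosphonate
Product: 33 (1R,3S,4E)-4-[(2E,4E,6E)-7-iodo-3-methylocta-2,4,6-trien-1-ylidene]-3,5,5-trimethylcyclohexane-1,3-diol
Conditions: NaN(SiMe3)2, THF, −78 to 0 °C (32 and base in 3 equiv)
Reagents that add atoms: none
Why: Horner–Wadsworth–Emmons olefination of the enal with the allylic phosphonate anion is E-selective for the new C10'=C11' alkene; the two hydroxyls ride through as sodium alkoxides (hence the excess of anion) and the alkenyl iodide is inert to the base at low temperature.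

Step 22
Reactants: 16 C22 alkenylstannane; 33 C18 alkenyl iodide
Product: 34 3-O-(tert-butyldimethylsilyl) ether of the target (silyl group on the ring A hydroxyl)
Conditions: Pd2(dba)3 (5 mol%), AsPh3 (40 mol%), NMP, 25 °C, dark, argon
Reagents that add atoms: none
Why: Zerovalent palladium inserts into the C13'–I bond of 33 with retention, the (E)-alkenyl group of 16 is transferred from tin to palladium (AsPh3, a weak donor, speeds this transmetalation at room temperature), and reductive elimination forges the C13'–C14' single bond between the two alkene carbons. The closest known reaction type is the Stille alkenyl–alkenyl coupling of polyenyl stannanes with alkenyl iodides used to finish carotenoid and other polyene chains. No ring is closed and no stereocentre is created; the E geometries of C14'=C15' and C12'=C13' are carried over from 16 and 33 because all three elementary steps proceed with retention. The selectivity needed is cross-coupling without homocoupling, protodestannylation or E/Z scrambling of the eleven conjugated alkenes. It should be secured by the unhindered CH=CH–Sn terminus, the reactive iodide on the methyl-bearing carbon, the absence of acid, base and heat, and the exclusion of light and oxygen. The neutral medium also leaves the tertiary allylic C5' hydroxyl and the C3' hydroxyl untouched, so ring B needs no protecting group.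

Step 23
Reactants: 34 silyl ether of the target
Product: 35 (3S,3'R,5'S,6E,6'E)-4,5'-retro-β,β-carotene-3,3',5'-triol (CNP0269135.1)
Conditions: Bu4NF, THF, 0 to 25 °C
Reagents that add atoms: none
Why: Fluoride-induced cleavage of the allylic silyl ether under non-acidic conditions frees the C3 hydroxyl without ionizing the tertiary allylic C5' alcohol or disturbing the polyene.

Compound list
1 | ketoisophorone (2,6,6-trimethylcyclohex-2-ene-1,4-dione) | CC1=CC(=O)CC(C)(C)C1=O | starting material
2 | (4S)-4-hydroxy-2,6,6-trimethylcyclohex-2-en-1-one | CC1=C[C@@H](O)CC(C)(C)C1=O | intermediate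
3 | (4S)-4-(tert-butyldimethylsilyloxy)-2,6,6-trimethylcyclohex-2-en-1-one | CC1=C[C@@H](O[Si](C)(C)C(C)(C)C)CC(C)(C)C1=O | intermediate
4 | ethynylmagnesium bromide | C#C[Mg]Br | starting material
5 | (4S)-4-(tert-butyldimethylsilyloxy)-1-ethynyl-2,6,6-trimethylcyclohex-2-en-1-ol (both C1 epimers) | CC1=C[C@@H](O[Si](C)(C)C(C)(C)C)CC(C)(C)C1(O)C#C | intermediate
6 | (2E)-2-[(4S)-4-(tert-butyldimethylsilyloxy)-2,6,6-trimethylcyclohex-2-en-1-ylidene]acetaldehyde | CC1=C[C@@H](O[Si](C)(C)C(C)(C)C)CC(C)(C)\C1=C/C=O | intermediate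
7 | 2-(triphenylphosphoranylidene)propanal | CC(C=O)=P(c1ccccc1)(c1ccccc1)c1ccccc1 | starting material
8 | (2E,4E)-4-[(4S)-4-(tert-butyldimethylsilyloxy)-2,6,6-trimethylcyclohex-2-en-1-ylidene]-2-methylbut-2-enal | CC1=C[C@@H](O[Si](C)(C)C(C)(C)C)CC(C)(C)\C1=C/C=C(C)/C=O | intermediate
9 | N-methoxy-N-methyl-2-(triphenylphosphoranylidene)acetamide | CON(C)C(=O)C=P(c1ccccc1)(c1ccccc1)c1ccccc1 | starting material
10 | (2E,4E,6E)-6-[(4S)-4-(tert-butyldimethylsilyloxy)-2,6,6-trimethylcyclohex-2-en-1-ylidene]-N-methoxy-N,4-dimethylhexa-2,4-dienamide | CC1=C[C@@H](O[Si](C)(C)C(C)(C)C)CC(C)(C)\C1=C/C=C(C)/C=C/C(=O)N(C)OC | intermediate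
11 | (2E,4E,6E)-6-[(4S)-4-(tert-butyldimethylsilyloxy)-2,6,6-trimethylcyclohex-2-en-1-ylidene]-4-methylhexa-2,4-dienal | CC1=C[C@@H](O[Si](C)(C)C(C)(C)C)CC(C)(C)\C1=C/C=C(C)/C=C/C=O | intermediate
12 | (2E,4E,6E,8E)-8-[(4S)-4-(tert-butyldimethylsilyloxy)-2,6,6-trimethylcyclohex-2-en-1-ylidene]-2,6-dimethylocta-2,4,6-trienal | CC1=C[C@@H](O[Si](C)(C)C(C)(C)C)CC(C)(C)\C1=C/C=C(C)/C=C/C=C(C)/C=O | intermediate
13 | iodoform | IC(I)I | starting material
14 | tert-butyl{[(1S,4E)-4-[(2E,4E,6E,8E)-9-iodo-3,7-dimethylnona-2,4,6,8-tetraen-1-ylidene]-3,5,5-trimethylcyclohex-2-en-1-yl]oxy}dimethylsilane | CC1=C[C@@H](O[Si](C)(C)C(C)(C)C)CC(C)(C)\C1=C/C=C(C)/C=C/C=C(C)/C=C/I | intermediate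
15 | (E)-1,2-bis(tributylstannyl)ethene | CCCC[Sn](CCCC)(CCCC)/C=C/[Sn](CCCC)(CCCC)CCCC | starting material
16 | tributyl{(1E,3E,5E,7E,9E,11E)-11-[(4S)-4-(tert-butyldimethylsilyloxy)-2,6,6-trimethylcyclohex-2-en-1-ylidene]-5,9-dimethylundeca-1,3,5,7,9-pentaen-1-yl}stannane | CC1=C[C@@H](O[Si](C)(C)C(C)(C)C)CC(C)(C)\C1=C/C=C(C)/C=C/C=C(C)/C=C/C=C/[Sn](CCCC)(CCCC)CCCC | intermediate
17 | lithium (4R)-4-(tert-butyldimethylsilyloxy)-2,6,6-trimethylcyclohex-1-en-1-olate | [Li+].CC1=C([O-])C(C)(C)C[C@H](O[Si](C)(C)C(C)(C)C)C1 | intermediate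
18 | (4R)-4-(tert-butyldimethylsilyloxy)-2,6,6-trimethylcyclohex-1-en-1-yl trifluoromethanesulfonate | CC1=C(OS(=O)(=O)C(F)(F)F)C(C)(C)C[C@H](O[Si](C)(C)C(C)(C)C)C1 | intermediate
19 | allyltributylstannane | C=CC[Sn](CCCC)(CCCC)CCCC | starting material
20 | tert-butyldimethyl{[(1R)-3,5,5-trimethyl-4-(prop-2-en-1-yl)cyclohex-3-en-1-yl]oxy}silane | CC1=C(CC=C)C(C)(C)C[C@H](O[Si](C)(C)C(C)(C)C)C1 | intermediate
21 | (1R)-3,5,5-trimethyl-4-(prop-2-en-1-yl)cyclohex-3-en-1-ol | CC1=C(CC=C)C(C)(C)C[C@H](O)C1 | intermediate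
22 | methacrolein | CC(=C)C=O | starting material
23 | (2E)-4-[(4R)-4-hydroxy-2,6,6-trimethylcyclohex-1-en-1-yl]-2-methylbut-2-enal | CC1=C(C/C=C(\C)C=O)C(C)(C)C[C@H](O)C1 | intermediate
24 | (2E)-4-[(1R,4S,6S)-4-hydroxy-2,2,6-trimethyl-7-oxabicyclo[4.1.0]heptan-1-yl]-2-methylbut-2-enal | O=C/C(C)=C/C[C@]12O[C@@]1(C)C[C@@H](O)CC2(C)C | intermediate
25 | (2E,4E)-4-[(2S,4S)-2,4-dihydroxy-2,6,6-trimethylcyclohexylidene]-2-methylbut-2-enal | O=C/C(C)=C/C=C1\C(C)(C)C[C@H](O)C[C@]1(C)O | intermediate
26 | (1R,3S,4E)-3-hydroxy-3,5,5-trimethyl-4-[(2E)-3-methyl-4-oxobut-2-en-1-ylidene]cyclohexyl 4-nitrobenzoate | O=C/C(C)=C/C=C1\C(C)(C)C[C@@H](OC(=O)c2ccc(cc2)[N+](=O)[O-])C[C@]1(C)O | intermediate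
27 | (2E,4E)-4-[(2S,4R)-2,4-dihydroxy-2,6,6-trimethylcyclohexylidene]-2-methylbut-2-enal | O=C/C(C)=C/C=C1\C(C)(C)C[C@@H](O)C[C@]1(C)O | intermediate
28 | but-2-yn-1-ol | CC#CCO | starting material
29 | chlorobis(cyclopentadienyl)zirconium (E)-alkenyl species of the zirconium alkoxide of but-2-yn-1-ol (zirconium on C3; cyclopentadienyl rings drawn η1) | C/C(=C\CO[Zr](Cl)(C1C=CC=C1)C1C=CC=C1)[Zr](Cl)(C1C=CC=C1)C1C=CC=C1 | intermediate
30 | (2E)-3-iodobut-2-en-1-ol | OC/C=C(\C)I | intermediate
31 | (2E)-1-bromo-3-iodobut-2-ene | BrC/C=C(\C)I | intermediate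
32 | diethyl [(2E)-3-iodobut-2-en-1-yl]phosphonate | CCOP(=O)(OCC)C/C=C(\C)I | intermediate
33 | (1R,3S,4E)-4-[(2E,4E,6E)-7-iodo-3-methylocta-2,4,6-trien-1-ylidene]-3,5,5-trimethylcyclohexane-1,3-diol | I/C(C)=C/C=C/C(C)=C/C=C1\C(C)(C)C[C@@H](O)C[C@]1(C)O | intermediate
34 | 3-O-(tert-butyldimethylsilyl) ether of (3S,3'R,5'S,6E,6'E)-4,5'-retro-β,β-carotene-3,3',5'-triol | CC1=C[C@@H](O[Si](C)(C)C(C)(C)C)CC(C)(C)\C1=C/C=C(C)/C=C/C=C(C)/C=C/C=C/C(C)=C/C=C/C(C)=C/C=C1\C(C)(C)C[C@@H](O)C[C@]1(C)O | intermediate
35 | (3S,3'R,5'S,6E,6'E)-4,5'-retro-β,β-carotene-3,3',5'-triol (CNP0269135.1) | CC1=C[C@@H](O)CC(C)(C)\C1=C/C=C(C)/C=C/C=C(C)/C=C/C=C/C(C)=C/C=C/C(C)=C/C=C1\C(C)(C)C[C@@H](O)C[C@]1(C)O | target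

Total step count: 23.
Longest linear sequence: 12 steps (steps 1, 2, 11–17, 21, 22, 23; the ring A line, steps 1–10, 22, 23, is equally long).

The three steps most likely to fail

Step 15. Process at risk: delivery of oxygen to the wrong face, or sluggish epoxidation of the hindered tetrasubstituted alkene with competing oxidation of the aldehyde. The fallback sets out from 23 and returns at 25, bypassing steps 15 and 16. Dye-sensitized photooxygenation of 23 (O2, tetraphenylporphyrin, visible light, CH2Cl2, −20 °C) is a Schenck ene reaction in which singlet oxygen bonds to C5' and takes a hydrogen from the doubly allylic C7', the position geminal to the bulky C1' carbon. It would give the C5' hydroperoxide F1 with the C6'=C7' alkene already in place, and PPh3 would reduce it to 25.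

Step 17. Process at risk: elimination instead of substitution at the hindered C3' oxyphosphonium ion, whose back side is flanked by two syn methyl groups, or incomplete inversion. The fallback sets out from 25 and returns at 33. Compound 25 is taken through the conditions of step 21 with 32 to the C3'-epimeric diol iodide F2. Dess–Martin periodinane (NaHCO3, CH2Cl2) would oxidize only the secondary hydroxyl to the β-hydroxy ketone F3. Evans–Saksena reduction (Me4NBH(OAc)3, MeCN/AcOH, −30 °C) would then deliver hydride from boron bound to the C5' oxygen and should give the 1,3-anti diol 33.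

Step 22. Process at risk: E/Z scrambling, protodestannylation and homocoupling while two light-sensitive polyenes wait for a slow transmetalation. The fallback sets out from 14 and 33 and returns at 34. Sonogashira coupling of 14 with ethynyltrimethylsilane (Pd(PPh3)2Cl2, CuI, Et3N, THF) would give the silyl enyne F4, and K2CO3 in MeOH the terminal enyne F5. Hydroboration with pinacolborane (Cp2Zr(H)Cl cat., CH2Cl2) would give the (E)-alkenylboronate F6. Suzuki–Miyaura coupling of F6 with 33 (Pd(PPh3)4, TlOEt, THF/H2O, 25 °C) would form the same C13'–C14' bond through boron instead of tin and give 34.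

Further compounds
F1 | step 15 | (2E,4E)-4-[(2S,4S)-2-hydroperoxy-4-hydroxy-2,6,6-trimethylcyclohexylidene]-2-methylbut-2-enal | O=C/C(C)=C/C=C1\C(C)(C)C[C@H](O)C[C@]1(C)OO
F2 | step 17 | (1S,3S,4E)-4-[(2E,4E,6E)-7-iodo-3-methylocta-2,4,6-trien-1-ylidene]-3,5,5-trimethylcyclohexane-1,3-diol | I/C(C)=C/C=C/C(C)=C/C=C1\C(C)(C)C[C@H](O)C[C@]1(C)O
F3 | step 17 | (3S,4E)-3-hydroxy-4-[(2E,4E,6E)-7-iodo-3-methylocta-2,4,6-trien-1-ylidene]-3,5,5-trimethylcyclohexan-1-one | I/C(C)=C/C=C/C(C)=C/C=C1\C(C)(C)CC(=O)C[C@]1(C)O
F4 | step 22 | tert-butyl{[(1S,4E)-4-[(2E,4E,6E,8E)-3,7-dimethyl-11-(trimethylsilyl)undeca-2,4,6,8-tetraen-10-yn-1-ylidene]-3,5,5-trimethylcyclohex-2-en-1-yl]oxy}dimethylsilane | CC1=C[C@@H](O[Si](C)(C)C(C)(C)C)CC(C)(C)\C1=C/C=C(C)/C=C/C=C(C)/C=C/C#C[Si](C)(C)C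
F5 | step 22 | tert-butyl{[(1S,4E)-4-[(2E,4E,6E,8E)-3,7-dimethylundeca-2,4,6,8-tetraen-10-yn-1-ylidene]-3,5,5-trimethylcyclohex-2-en-1-yl]oxy}dimethylsilane | CC1=C[C@@H](O[Si](C)(C)C(C)(C)C)CC(C)(C)\C1=C/C=C(C)/C=C/C=C(C)/C=C/C#C
F6 | step 22 | pinacol ester of (1E,3E,5E,7E,9E,11E)-11-[(4S)-4-(tert-butyldimethylsilyloxy)-2,6,6-trimethylcyclohex-2-en-1-ylidene]-5,9-dimethylundeca-1,3,5,7,9-pentaen-1-ylboronic acid | CC1=C[C@@H](O[Si](C)(C)C(C)(C)C)CC(C)(C)\C1=C/C=C(C)/C=C/C=C(C)/C=C/C=C/B1OC(C)(C)C(C)(C)O1
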